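In a one-step world the left-handed product climbs with the catalyst charge until the left-handed substrate is gone. Here self-condensation may compete for the partner, so I looked for the concentration that sets the pace of capture, and took the active catalyst.

common to all: left-handed substrate 0.30 M; right-handed substrate 0.30 M
- north: solid reagent 0.36 M; free catalyst 0.28 mM; impurity 0.18 mM; run made earlier
- south-west: solid reagent 0.36 M; free catalyst 0.28 mM; impurity 0.060 mM; run made earlier
- dusk: solid reagent 0.360 M; free catalyst 0.28 mM; impurity 0.12 mM; time 80 min
- autumn: solid reagent 0.360 M; free catalyst 0.80 mM; impurity 0.12 mM; time 80 min

| run | time / min | right-handed substrate / % | left-handed substrate / % | left-handed product / % |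
|---|---|---|---|---|
| north | 6.00 | 51 | 49 | 2 |
| north | 15.0 | 49 | 44 | 6 |
| north | 20.0 | 51 | 44 | 5 |
| north | 30.0 | 51 | 43 | 7 |
| north | 40.0 | 51 | 40 | 10 |
| north | 50.0 | 50 | 41 | 10 |
| south-west | 2.50 | 51 | 50 | 0 |
| south-west | 8.00 | 51 | 48 | 2 |
| south-west | 15.0 | 47 | 42 | 7 |
| south-west | 20.0 | 50 | 39 | 10 |
| south-west | 30.0 | 51 | 34 | 16 |
| south-west | 40.0 | 47 | 32 | 22 |
| south-west | 50.0 | 47 | 32 | 20 |

(readings scatter by 1.5 percentage points)

- free catalyst is single-handed; left-handed substrate and right-handed substrate are mirror images of each other, charged as a racemate, each of them at the stated concentration
- as a solid, counted per litre of solution: solid reagent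
- steps thought possible: partner + free catalyst + left-handed substrate -> free catalyst + left-handed product; partner + free catalyst + right-handed substrate -> free catalyst + right-handed product; solid reagent <-> partner; 2 partner -> self-condensation product; free catalyst + impurity -> spent catalyst
- at the start none of the solid reagent is in solution
- an excess is below zero if the other one leads
- no earlier run changes the charge of free catalyst; that part of a forecast is a guess

* which of the two ends with the higher excess of right-handed substrate over left-handed substrate among what is left of the two ("neither" if they lie within 2 percentage points) (dusk / autumn / neither)
* excess of right-handed substrate over left-handed substrate among what is left of the two at the end, dusk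
* excess of right-handed substrate over left-handed substrate among what is left of the two at the end, autumn

I ordered events from the fastest. I put the impurity first, taking it to remove free catalyst one for one, leaving 0.100 mM active in north and 0.220 mM in south-west. The last two readings of left-handed product average 10.0% in north and 21.0% in south-west, a ratio of 2.10, against 2.20 for the active catalyst. Next I took the solid reagent to dissolve and the partner to be shared between capture, first order in partner, and self-condensation, second order, until the left-handed product levelled near 40.0 min in south-west. Slowest I put the right-handed substrate, reading 50% in north and 47% in south-west at the last readings, so I held it at 50.0%.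

By those readings capture took 16.7% of the solid reagent in north and 35.0% in south-west. Straight proportion gives autumn 68.0% left-handed product, more than the 50.0% of the pair charged as left-handed substrate, so I took the share as active catalyst over active catalyst plus a constant. North gives 0.500 mM and south-west 0.409 mM, mean 0.454 mM: the even-split catalyst, the active catalyst at which capture and self-condensation divide the solid reagent equally.

Dusk, with 0.160 mM active, gets a share of 26.0%, so 15.6% left-handed product and an excess of 18.5%. Autumn, with 0.680 mM, gets 59.9%, so 36.0% and 56.2%.

The forecast named autumn, with 18% (12% to 26%) for dusk and 45% (30% to 68%) for autumn, which “captures more partner, though not in proportion”. My autumn figure stood higher.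

Dusk ended at 20.8% and autumn at 54.7%, with 17.6% left-handed product in dusk against my 15.6% and 35.8% in autumn against my 36.0%.

    partner + free catalyst + left-handed substrate → free catalyst + left-handed product (k = 615 /M²/min)
    partner + free catalyst + right-handed substrate → free catalyst + right-handed product (k = 16.1 /M²/min)
    solid reagent ⇌ partner, rate k3*(cs3 - [partner]) while solid is left; crystals form when [partner] > cs3 (solubility = 0.290 M, k = 0.0726 /min)
    2 partner → self-condensation product (k = 0.325 /M/min)
    free catalyst + impurity → spent catalyst (k = 60300 /M/min)

The neighbour flask is autumn with its solid reagent cut to 0.14 M, so it keeps the 0.680 mM active catalyst. With the even-split catalyst scaled to that charge, 0.177 mM, the share is 79.4%, which gives 18.5% left-handed product and an excess of 22.7%. That flask gave 17.8% left-handed product and an excess of 21.0%, with 0.067% of the solid reagent, the limiting reagent, left, solid or dissolved.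

The runs are simulated from invented constants, noise included.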